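## Analysis of the target

Coloratanin A (17) is an isoflavone: a benzo ring A is fused to a 4-pyranone ring C (O1, C2, C3, C4, C4a, C8a), and the aryl ring B sits on C3. Ring A carries hydroxyls at C5 and C7 and a 3-methylbut-2-enyl (prenyl) group at C6 between them, while ring B carries a hydroxyl at C4' and a 3-hydroxy-3-methylbutyl chain at C3'. There is no stereocentre and no stereogenic double bond, so the problem is one of regiochemistry and of the order in which functional groups appear. Three groups are sensitive: the prenyl alkene flanked by two phenols, which acid closes to a dimethylchroman and hydrogenation saturates; the tertiary alcohol, which acid would dehydrate or cyclise onto the C4' phenol; and C2 of the pyranone, which hydroxide or nucleophilic amines attack with ring opening. The difficulty is that the two five-carbon side chains must arrive by orthogonal chemistry, one saturated and hydrated and one olefinic, and that the prenyl group must go to C6 and not to C8. The strategy rests on the fact that C4a is ortho to O1. In a ring A that does not yet carry the C6 substituent, the two carbons ortho to O1 are equivalent by symmetry and activated by the C5 and C7 oxygens. An aryl vinyl ether O1–C2=C3 that carries the C4 carboxyl group on C3 can therefore be acylated at C4a with only one possible outcome.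

## Retrosynthetic reasoning

**O–Si bonds (17 from 16).** The 7-OH and 4'-OH are masked as silyl ethers in 16 and released last. Desilylation under buffered, near-neutral conditions is chosen because the completed molecule tolerates neither acid (prenyl and tertiary alcohol next to phenols) nor strong base (pyranone C2).

**C6–prenyl bond (16 from 15, 15 from 14).** The prenyl group survives neither hydrogenolysis nor the acidic ring closure, so it is attached after both, by a Stille coupling at the C6 iodide 15. The iodide comes from 14, where the 5-OH is left free on purpose. Hydrogen-bonded to the C4 carbonyl, it steers the electrophile to its ortho carbon C6, while silyl ethers mute the 7-O and ring B.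

**Silyl ethers, benzyl ethers and the ring B chain (14 from 13, 13 from 12, 12 from 10 and 11).** Tetraol 13 is silylated only at its two free, unchelated phenols. 13 comes from 12 by a single hydrogenation that saturates the styrenyl alkene and removes all three benzyl groups, so the benzyl protection costs no separate step. The C3'–C bond of 12 is cut by a Heck disconnection to aryl bromide 10 and the tertiary allylic alcohol 11. The acid-sensitive tertiary alcohol thus enters only after the acidic key step.

**C4–C4a bond (10 from 8 through 9).** This is the key disconnection. It turns ring C into the (Z)-3-aryloxy-2-arylacrylic acid 8, whose ring A is a symmetrical 3,5-dioxygenated aryl ether. The forward reaction activates the carboxyl group as the mixed anhydride 9 and acylates the ring carbon ortho to the ether oxygen. The cut is made here and not at O1–C2 or C2–C3 because it is the only ring C bond whose formation is intramolecular, regiochemically degenerate, and leaves the ring B bromide untouched.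

**O1–C2 bond (8 from 7, 7 from 5 and 6).** Acid 8 is the saponification product of ester 7. The vinyl ether C–O bond of 7 is cut to the phenol 6 and the enol tosylate 5; forward, this is an addition–elimination at the β-carbon of an acrylate. The tosylate geometry (Z) is carried into 7.

**C2–C3 bond and the ring B building block (5 from 4, 4 from 3, 3 from 2, 2 from 1).** The C2 carbon is a formyl group introduced by a crossed Claisen formylation of the arylacetate 3, giving enol 4, which is tosylated to 5. Ester 3 comes from the bromophenol acid 1 by esterification (2) and O-benzylation.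

## Alternatives that were turned down

Alternative 1: Ring C would be cut at C3–C4 and at O1–C2. In the forward direction the morpholine enamine A3, made from the ring B arylacetaldehyde, would be acylated on carbon by the salicyloyl chloride A2 (2-acetoxy-4,6-bis(benzyloxy)benzoyl chloride). Removal of the ortho acetate with methanol would then free a phenoxide that adds to the enaminone and expels morpholine, giving isoflavone A1.
- For it: the route is convergent, ring C forms without acid, and the ring B chain can therefore be complete (as its triethylsilyl ether) before the coupling. No alkene geometry has to be right. On convergence and mildness it is stronger than the chosen route.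
- Against it: A2 needs a phloroglucinol carboxylic acid with three differentiated oxygens (one acetate, two benzyl ethers), so the symmetry that makes phenol 6 convenient is lost. The acid chloride is doubly ortho-substituted and slow to react. A3 derives from an arylacetaldehyde that is prone to self-condensation and must itself be built over several steps (Heck coupling, selective alkene reduction in the presence of a benzyl ether, silylation, adjustment to the aldehyde).
- Comparison: the end game after A1 is the same as after 12, so the extra fragment work is not repaid. The chosen route uses the commercial acid 1 and the symmetrical phenol 6 directly.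

Alternative 2: Ring A would be cut at four bonds and grown on a preformed pyranone. Photolysis of the diazoketone A5 would expel nitrogen and give, by Wolff rearrangement, a vinylketene. [2+2] Cycloaddition of the siloxyalkyne A6, four-electron opening of the resulting cyclobutenone and six-electron electrocyclisation would then deliver the phenol A4.
- For it: the prenyl group arrives at C6 by construction, so the C6/C8 question never arises, and the three ring A substituents are differentiated in one step. On regiocontrol of the prenyl group it is clearly stronger than the chosen route.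
- Against it: A5 is a 5-aryl-2-(diazoacetyl)pyran-4-one that needs a long, unusual synthesis. A6 is a skipped enyne ynol ether of limited stability. 4-Pyranones are themselves photoactive, so the Wolff step competes with chromophore chemistry.
- Comparison: several steps of this route would be uncertain, whereas the chosen route concentrates its risk in one classical acylation and uses a directed iodination for C6.

Alternative 3: Ring C would be cut at C4–C4a, C2–C3 and O1–C2 and assembled in one pot. Phloroglucinol A8 would be acylated by acid 1 under BF3·OEt2 to the deoxybenzoin A9. A formylating reagent made from DMF and CH3SO2Cl would then add the C2 carbon at the methylene, and closure by an ortho hydroxyl would give isoflavone A7.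
- For it: it is by far the shortest way to the isoflavone core, needs no protecting group and uses a well-established reaction type. On step economy it is stronger than the chosen route.
- Against it: A7 is a polar free triphenol with an aryl bromide. The following Heck coupling and every purification must be done on that material, or three protecting groups must be added afterwards. The hot Lewis-acid step also has to stop at monoacylation of A8.
- Comparison: the chosen route pays about five more steps. In return it gives lipophilic intermediates, a ring closure at 0 °C and a protected bromide 10 ready for the Heck coupling, and its benzyl groups come off in the hydrogenation that is needed anyway.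

Key step: step 7

Assumption on materials: compounds 1, 6 and 11 and tributyl(3-methylbut-2-enyl)stannane are taken as purchasable.
Assumption on geometry: 4, 5, 7 and 8 are written as single Z isomers. Geometric purity is not essential, because the key step is expected to equilibrate the isomers.

## Route

Step 1
Reactants: 1 3-bromo-4-hydroxyphenylacetic acid
Product: 2 methyl (3-bromo-4-hydroxyphenyl)acetate
Conditions: MeOH, H2SO4 (cat.), reflux
Reagents that add atoms: methanol, CO
Why: Fischer esterification; the phenol and the aryl bromide are inert to acidic methanol.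

Step 2
Reactants: 2 methyl (3-bromo-4-hydroxyphenyl)acetate
Product: 3 methyl [4-(benzyloxy)-3-bromophenyl]acetate
Conditions: BnBr, K2CO3, acetone, reflux
Reagents that add atoms: benzyl bromide, BrCc1ccccc1
Why: Williamson ether synthesis; K2CO3 deprotonates the ortho-bromophenol but not the ester α-methylene, so only O-benzylation is expected.

Step 3
Reactants: 3 methyl [4-(benzyloxy)-3-bromophenyl]acetate
Product: 4 methyl (Z)-2-[4-(benzyloxy)-3-bromophenyl]-3-hydroxyacrylate (enol form of the α-formyl ester)
Conditions: HCO2Me, NaH, THF, 0 °C to rt; then aq. HCl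
Reagents that add atoms: methyl formate, COC=O
Why: Crossed Claisen condensation (formylation) with a non-enolisable formate; deprotonation of the product drives it to completion, and acidification should give the hydrogen-bonded enol.

Step 4
Reactants: 4 methyl (Z)-2-[4-(benzyloxy)-3-bromophenyl]-3-hydroxyacrylate
Product: 5 methyl (Z)-2-[4-(benzyloxy)-3-bromophenyl]-3-(tosyloxy)acrylate
Conditions: TsCl, N-methylimidazole, LiOH·H2O, CH2Cl2, 0 °C
Reagents that add atoms: p-toluenesulfonyl chloride, Cc1ccc(cc1)S(Cl)(=O)=O
Why: O-sulfonylation of a lithium-chelated enolate by the N-sulfonylimidazolium species; lithium bridging the enolate oxygen and the ester carbonyl should place the tosyloxy group cis to the ester (Z).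

Step 5
Reactants: 5 methyl (Z)-2-[4-(benzyloxy)-3-bromophenyl]-3-(tosyloxy)acrylate; 6 3,5-bis(benzyloxy)phenol
Product: 7 methyl (Z)-3-[3,5-bis(benzyloxy)phenoxy]-2-[4-(benzyloxy)-3-bromophenyl]acrylate
Conditions: K2CO3, DMF, 0 °C to rt
Reagents that add atoms: none
Why: Nucleophilic vinylic substitution by addition–elimination at the β-carbon of the acrylate; loss of tosylate from the intermediate ester enolate is faster than C–C rotation, so the Z geometry should be retained, and the aryl bromide is untouched.

Step 6
Reactants: 7 methyl (Z)-3-[3,5-bis(benzyloxy)phenoxy]-2-[4-(benzyloxy)-3-bromophenyl]acrylate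
Product: 8 (Z)-3-[3,5-bis(benzyloxy)phenoxy]-2-[4-(benzyloxy)-3-bromophenyl]acrylic acid
Conditions: LiOH, THF/MeOH/H2O, rt; then 1 M HCl to pH 3, 0 °C
Reagents that add atoms: lithium hydroxide, [Li+].[OH-]
Why: Saponification by acyl–oxygen cleavage; the carboxylate formed is no longer a Michael acceptor, which protects the vinyl ether, and the cold, mildly acidic work-up avoids enol ether hydrolysis.

Step 7
Reactants: 8 (Z)-3-[3,5-bis(benzyloxy)phenoxy]-2-[4-(benzyloxy)-3-bromophenyl]acrylic acid
Product: 10 5,7-bis(benzyloxy)-3-[4-(benzyloxy)-3-bromophenyl]chromen-4-one, via mixed trifluoroacetic anhydride 9 (not isolated)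
Conditions: (CF3CO)2O (1.5 equiv), CH2Cl2, 0 °C to rt
Reagents that add atoms: none
Why: Acid 8 and the anhydride should form the mixed anhydride 9 at once; its acyl carbon (future C4), further activated by the CF3CO2H released, is attacked by the ring A carbon ortho to the vinyl ether oxygen (future C4a), and loss of a proton from the Wheland intermediate and of trifluoroacetate gives the aromatic pyranone. The closest known reaction type is the intramolecular Friedel–Crafts acylation of 3-aryloxyacrylic acids to chromones, the ring-closing stage of the Simonis chromone synthesis. Ring C closes as a six-membered ring by attack on the exocyclic acyl C=O (6-exo-trig at the acyl carbon), and no stereocentre is created. Regioselectivity is secured by the substrate: the two carbons ortho to O1 are equivalent by rotation about the O–aryl bond, each is ortho to one benzyloxy group and para to the other, and the para carbon cannot reach the acyl group. The step also needs the Z geometry (carboxyl cis to aryloxy), which steps 4 and 5 set; any E isomer should equilibrate under the reaction conditions by reversible addition of trifluoroacetate at the future C2 of the push–pull alkene or by C-protonation to the oxocarbenium ion, and only the Z form is drained irreversibly. Intramolecular acylation has to outrun trifluoroacetylation of ring A, for which the anhydride is kept near stoichiometric at 0 °C; ring B is deactivated by bromine and cannot close a reasonable ring. Partial loss of the acid-labile 5-O-benzyl group would be harmless, since all benzyl ethers are removed in step 9.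

Step 8
Reactants: 10 5,7-bis(benzyloxy)-3-[4-(benzyloxy)-3-bromophenyl]chromen-4-one; 11 2-methylbut-3-en-2-ol
Product: 12 5,7-bis(benzyloxy)-3-{4-(benzyloxy)-3-[(E)-3-hydroxy-3-methylbut-1-en-1-yl]phenyl}chromen-4-one
Conditions: Pd(OAc)2 (cat.), P(o-tol)3, Et3N, DMF, 100 °C
Reagents that add atoms: none
Why: Mizoroki–Heck reaction; zerovalent palladium formed in situ from Pd(OAc)2 inserts into the C–Br bond and the aryl group adds to the terminal alkene carbon; β-hydride elimination can only occur on the benzylic side because the carbinol carbon is quaternary, giving the E-styrene, and Et3N is too poor a nucleophile to open the pyranone.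

Step 9
Reactants: 12 5,7-bis(benzyloxy)-3-{4-(benzyloxy)-3-[(E)-3-hydroxy-3-methylbut-1-en-1-yl]phenyl}chromen-4-one
Product: 13 5,7-dihydroxy-3-[4-hydroxy-3-(3-hydroxy-3-methylbutyl)phenyl]chromen-4-one
Conditions: H2 (1 atm), 10% Pd/C, THF/MeOH, rt
Reagents that add atoms: none
Why: Heterogeneous hydrogenation and hydrogenolysis; the styrenyl alkene should saturate first, which removes the allylic activation of the tertiary C–O bond, and the three O-benzyl groups then cleave; the vinylogous-ester C2=C3 bond of the pyranone reduces much more slowly at 1 atm, so the reaction is stopped after uptake of four equivalents.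

Step 10
Reactants: 13 5,7-dihydroxy-3-[4-hydroxy-3-(3-hydroxy-3-methylbutyl)phenyl]chromen-4-one
Product: 14 7-(tert-butyldimethylsilyloxy)-3-[4-(tert-butyldimethylsilyloxy)-3-(3-hydroxy-3-methylbutyl)phenyl]-5-hydroxychromen-4-one
Conditions: TBSCl (2.2 equiv), imidazole, DMF, 0 °C to rt
Reagents that add atoms: tert-butyldimethylsilyl chloride, CC(C)(C)[Si](C)(C)Cl
Why: Selective O-silylation; the 7-OH and 4'-OH are free acidic phenols, the 5-OH is locked in a hydrogen bond to the C4 carbonyl, and the tertiary alcohol is too hindered for this reagent.

Step 11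
Reactants: 14 7-(tert-butyldimethylsilyloxy)-3-[4-(tert-butyldimethylsilyloxy)-3-(3-hydroxy-3-methylbutyl)phenyl]-5-hydroxychromen-4-one
Product: 15 7-(tert-butyldimethylsilyloxy)-3-[4-(tert-butyldimethylsilyloxy)-3-(3-hydroxy-3-methylbutyl)phenyl]-5-hydroxy-6-iodochromen-4-one
Conditions: BnMe3N·ICl2 (1.05 equiv), CaCO3, CH2Cl2/MeOH, rt
Reagents that add atoms: benzyltrimethylammonium dichloroiodate, C[N+](C)(C)Cc1ccccc1.Cl[I-]Cl
Why: Electrophilic aromatic iodination; with this reagent the free, chelated 5-OH of 5-hydroxy-7-alkoxy chromones directs to its ortho carbon C6, the silylated ring B is less activated, and CaCO3 removes HCl so that the silyl ethers and the tertiary alcohol survive.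

Step 12
Reactants: 15 7-(tert-butyldimethylsilyloxy)-3-[4-(tert-butyldimethylsilyloxy)-3-(3-hydroxy-3-methylbutyl)phenyl]-5-hydroxy-6-iodochromen-4-one
Product: 16 7-(tert-butyldimethylsilyloxy)-3-[4-(tert-butyldimethylsilyloxy)-3-(3-hydroxy-3-methylbutyl)phenyl]-5-hydroxy-6-(3-methylbut-2-en-1-yl)chromen-4-one
Conditions: tributyl(3-methylbut-2-enyl)stannane, Pd(PPh3)4 (cat.), DMF, 90 °C
Reagents that add atoms: tributyl(3-methylbut-2-en-1-yl)stannane, CC(C)=CC[Sn](CCCC)(CCCC)CCCC
Why: Stille coupling; zerovalent palladium adds to the C6–I bond and transmetalation at the tin-bearing CH2 should give the linear prenyl group; the neutral, base-free conditions tolerate the free 5-OH, the tertiary alcohol, the silyl ethers and the pyranone.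

Step 13
Reactants: 16 7-(tert-butyldimethylsilyloxy)-3-[4-(tert-butyldimethylsilyloxy)-3-(3-hydroxy-3-methylbutyl)phenyl]-5-hydroxy-6-(3-methylbut-2-en-1-yl)chromen-4-one
Product: 17 coloratanin A, 5,7-dihydroxy-3-[4-hydroxy-3-(3-hydroxy-3-methylbutyl)phenyl]-6-(3-methylbut-2-en-1-yl)chromen-4-one
Conditions: Bu4NF, AcOH, THF, 0 °C
Reagents that add atoms: none
Why: Fluoride cleavage of the two aryl silyl ethers; buffering with AcOH keeps the medium near neutral, so neither the base-sensitive pyranone nor the acid-sensitive prenyl group and tertiary alcohol are touched.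

## Compound list

1 | 3-bromo-4-hydroxyphenylacetic acid | OC(=O)Cc1ccc(O)c(Br)c1 | starting material
2 | methyl (3-bromo-4-hydroxyphenyl)acetate | COC(=O)Cc1ccc(O)c(Br)c1 | intermediate
3 | methyl [4-(benzyloxy)-3-bromophenyl]acetate | COC(=O)Cc1ccc(OCc2ccccc2)c(Br)c1 | intermediate
4 | methyl (Z)-2-[4-(benzyloxy)-3-bromophenyl]-3-hydroxyacrylate | COC(=O)/C(=C\O)c1ccc(OCc2ccccc2)c(Br)c1 | intermediate
5 | methyl (Z)-2-[4-(benzyloxy)-3-bromophenyl]-3-(tosyloxy)acrylate | COC(=O)/C(=C\OS(=O)(=O)c1ccc(C)cc1)c1ccc(OCc2ccccc2)c(Br)c1 | intermediate
6 | 3,5-bis(benzyloxy)phenol | Oc1cc(OCc2ccccc2)cc(OCc2ccccc2)c1 | starting material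
7 | methyl (Z)-3-[3,5-bis(benzyloxy)phenoxy]-2-[4-(benzyloxy)-3-bromophenyl]acrylate | COC(=O)/C(=C\Oc1cc(OCc2ccccc2)cc(OCc2ccccc2)c1)c1ccc(OCc2ccccc2)c(Br)c1 | intermediate
8 | (Z)-3-[3,5-bis(benzyloxy)phenoxy]-2-[4-(benzyloxy)-3-bromophenyl]acrylic acid | OC(=O)/C(c1ccc(OCc2ccccc2)c(Br)c1)=C\Oc1cc(OCc2ccccc2)cc(OCc2ccccc2)c1 | intermediate
9 | (Z)-3-[3,5-bis(benzyloxy)phenoxy]-2-[4-(benzyloxy)-3-bromophenyl]acrylic trifluoroacetic anhydride | O=C(OC(=O)C(F)(F)F)/C(c1ccc(OCc2ccccc2)c(Br)c1)=C\Oc1cc(OCc2ccccc2)cc(OCc2ccccc2)c1 | intermediate
10 | 5,7-bis(benzyloxy)-3-[4-(benzyloxy)-3-bromophenyl]chromen-4-one | O=c1c(-c2ccc(OCc3ccccc3)c(Br)c2)coc2cc(OCc3ccccc3)cc(OCc3ccccc3)c12 | intermediate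
11 | 2-methylbut-3-en-2-ol | CC(C)(O)C=C | starting material
12 | 5,7-bis(benzyloxy)-3-{4-(benzyloxy)-3-[(E)-3-hydroxy-3-methylbut-1-en-1-yl]phenyl}chromen-4-one | CC(C)(O)/C=C/c1cc(-c2coc3cc(OCc4ccccc4)cc(OCc4ccccc4)c3c2=O)ccc1OCc1ccccc1 | intermediate
13 | 5,7-dihydroxy-3-[4-hydroxy-3-(3-hydroxy-3-methylbutyl)phenyl]chromen-4-one | CC(C)(O)CCc1cc(-c2coc3cc(O)cc(O)c3c2=O)ccc1O | intermediate
14 | 7-(tert-butyldimethylsilyloxy)-3-[4-(tert-butyldimethylsilyloxy)-3-(3-hydroxy-3-methylbutyl)phenyl]-5-hydroxychromen-4-one | CC(C)(O)CCc1cc(-c2coc3cc(O[Si](C)(C)C(C)(C)C)cc(O)c3c2=O)ccc1O[Si](C)(C)C(C)(C)C | intermediate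
15 | 7-(tert-butyldimethylsilyloxy)-3-[4-(tert-butyldimethylsilyloxy)-3-(3-hydroxy-3-methylbutyl)phenyl]-5-hydroxy-6-iodochromen-4-one | CC(C)(O)CCc1cc(-c2coc3cc(O[Si](C)(C)C(C)(C)C)c(I)c(O)c3c2=O)ccc1O[Si](C)(C)C(C)(C)C | intermediate
16 | 7-(tert-butyldimethylsilyloxy)-3-[4-(tert-butyldimethylsilyloxy)-3-(3-hydroxy-3-methylbutyl)phenyl]-5-hydroxy-6-(3-methylbut-2-en-1-yl)chromen-4-one | CC(C)=CCc1c(O[Si](C)(C)C(C)(C)C)cc2occ(-c3ccc(O[Si](C)(C)C(C)(C)C)c(CCC(C)(C)O)c3)c(=O)c2c1O | intermediate
17 | coloratanin A | CC(C)=CCc1c(O)cc2occ(-c3ccc(O)c(CCC(C)(C)O)c3)c(=O)c2c1O | target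

## Step count and least certain steps

Total: 13 steps. Longest linear sequence: 13 steps (1 to 17); compounds 6 and 11 each enter in a single step.

**Step 7 (key step).**
- What may go wrong: the ring closure may be slow, because the acyl group of 9 is a vinylogous carbonate and because any E isomer must first isomerise. Intermolecular trifluoroacetylation of the electron-rich ring A, or acid-induced benzyl cleavage and migration, would then compete.
- Fallback (sets out from 3 and 6, returns at 10): it removes both the geometric requirement and the vinylogous deactivation. Ester 3 would be condensed with paraformaldehyde (K2CO3, Bu4NI, toluene, 80 °C) to methyl 2-[4-(benzyloxy)-3-bromophenyl]acrylate F1. Oxa-Michael addition of phenol 6 to F1 (cat. Cs2CO3, MeCN) should give racemic methyl 3-[3,5-bis(benzyloxy)phenoxy]-2-[4-(benzyloxy)-3-bromophenyl]propanoate F2. Ester F2 would be cleaved with Me3SnOH in 1,2-dichloroethane at 80 °C, which avoids β-elimination of the phenoxide, to 3-[3,5-bis(benzyloxy)phenoxy]-2-[4-(benzyloxy)-3-bromophenyl]propanoic acid F3. Friedel–Crafts closure of F3 with (CF3CO)2O should give racemic 5,7-bis(benzyloxy)-3-[4-(benzyloxy)-3-bromophenyl]chroman-4-one F4. Dehydrogenation of F4 with DDQ in dioxane at reflux leads back to 10.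

**Step 5.**
- What may go wrong: the phenoxide may attack sulfur instead of carbon, transferring the tosyl group and returning the enolate of 4. Reversible phenoxide addition to the product may erode the alkene geometry.
- Fallback (sets out from 4, returns at 7): enol 4 would be converted with (COCl)2 and catalytic DMF (Vilsmeier-type chlorination) into methyl (Z)-3-chloro-2-[4-(benzyloxy)-3-bromophenyl]acrylate F5. A mixture of geometric isomers would serve as well. With 6 and K2CO3 in DMF, F5 can only undergo substitution at carbon, giving 7.

**Step 6.**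
- What may go wrong: hydroxide may add to the β-carbon and expel the aryloxide instead of attacking the ester carbonyl.
- Fallback (sets out from 7, returns at 8): the methyl ester would be cleaved at the O–CH3 bond by LiI in pyridine at reflux, a substitution at the methyl group that involves no hard nucleophile at the acrylate. No new compound is made.

**Step 11.**
- What may go wrong: iodination may leak to C8 or go twice, and the C7 silyl ether may be lost by methanolysis.
- Fallback (sets out from 14, returns at 16): it reaches C6 by a sigmatropic route that has only one possible site. O-Allylation of the 5-OH of 14 under neutral Tsuji–Trost conditions (allyl methyl carbonate, Pd(PPh3)4, THF) would give 5-(allyloxy)-7-(tert-butyldimethylsilyloxy)-3-[4-(tert-butyldimethylsilyloxy)-3-(3-hydroxy-3-methylbutyl)phenyl]chromen-4-one F6. Claisen rearrangement of F6, catalysed by Eu(fod)3 (fod = 6,6,7,7,8,8,8-heptafluoro-2,2-dimethyloctane-3,5-dionate) in CHCl3 at 60 °C, can only go to C6, the single free ortho carbon of O5. It would give 6-allyl-7-(tert-butyldimethylsilyloxy)-3-[4-(tert-butyldimethylsilyloxy)-3-(3-hydroxy-3-methylbutyl)phenyl]-5-hydroxychromen-4-one F7. Cross-metathesis of F7 with 2-methylbut-2-ene and the second-generation Grubbs catalyst, (H2IMes)(PCy3)Cl2Ru=CHPh, in CH2Cl2 at 40 °C then gives 16.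

**Step 12.**
- What may go wrong: allyl transposition during transmetalation would give the 1,1-dimethylallyl isomer. Slow transmetalation at the doubly ortho-substituted iodide would allow protodeiodination.
- Fallback (sets out from 15, returns at 16): Suzuki–Miyaura coupling with 2-(3-methylbut-2-enyl)-4,4,5,5-tetramethyl-1,3,2-dioxaborolane, Pd(OAc)2, a bulky biarylphosphine chosen for linear selectivity and K3PO4 in THF/H2O at 40 °C. The base-assisted boron transmetalation is governed by the ligand and not by the tin reagent. Any silyl loss under the aqueous base is harmless before step 13. No new compound is made.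

## Further compounds

F1 | step 7 | methyl 2-[4-(benzyloxy)-3-bromophenyl]acrylate | COC(=O)C(=C)c1ccc(OCc2ccccc2)c(Br)c1
F2 | step 7 | methyl 3-[3,5-bis(benzyloxy)phenoxy]-2-[4-(benzyloxy)-3-bromophenyl]propanoate (racemic) | COC(=O)C(COc1cc(OCc2ccccc2)cc(OCc2ccccc2)c1)c1ccc(OCc2ccccc2)c(Br)c1
F3 | step 7 | 3-[3,5-bis(benzyloxy)phenoxy]-2-[4-(benzyloxy)-3-bromophenyl]propanoic acid (racemic) | OC(=O)C(COc1cc(OCc2ccccc2)cc(OCc2ccccc2)c1)c1ccc(OCc2ccccc2)c(Br)c1
F4 | step 7 | 5,7-bis(benzyloxy)-3-[4-(benzyloxy)-3-bromophenyl]chroman-4-one (racemic) | O=C1C(c2ccc(OCc3ccccc3)c(Br)c2)COc2cc(OCc3ccccc3)cc(OCc3ccccc3)c12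
F5 | step 5 | methyl (Z)-3-chloro-2-[4-(benzyloxy)-3-bromophenyl]acrylate | COC(=O)/C(=C\Cl)c1ccc(OCc2ccccc2)c(Br)c1
F0 | step 6 | none | none
F6 | step 11 | 5-(allyloxy)-7-(tert-butyldimethylsilyloxy)-3-[4-(tert-butyldimethylsilyloxy)-3-(3-hydroxy-3-methylbutyl)phenyl]chromen-4-one | CC(C)(O)CCc1cc(-c2coc3cc(O[Si](C)(C)C(C)(C)C)cc(OCC=C)c3c2=O)ccc1O[Si](C)(C)C(C)(C)C
F7 | step 11 | 6-allyl-7-(tert-butyldimethylsilyloxy)-3-[4-(tert-butyldimethylsilyloxy)-3-(3-hydroxy-3-methylbutyl)phenyl]-5-hydroxychromen-4-one | CC(C)(O)CCc1cc(-c2coc3cc(O[Si](C)(C)C(C)(C)C)c(CC=C)c(O)c3c2=O)ccc1O[Si](C)(C)C(C)(C)C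
F0 | step 12 | none | none
A1 | alternative 1 | 5,7-bis(benzyloxy)-3-[4-(benzyloxy)-3-(3-methyl-3-triethylsilyloxybutyl)phenyl]chromen-4-one | O=c1c(-c2ccc(OCc3ccccc3)c(CCC(C)(C)O[Si](CC)(CC)CC)c2)coc2cc(OCc3ccccc3)cc(OCc3ccccc3)c12
A2 | alternative 1 | 2-acetoxy-4,6-bis(benzyloxy)benzoyl chloride | CC(=O)Oc1cc(OCc2ccccc2)cc(OCc2ccccc2)c1C(Cl)=O
A3 | alternative 1 | 4-{(E)-2-[4-(benzyloxy)-3-(3-methyl-3-triethylsilyloxybutyl)phenyl]ethenyl}morpholine | CC[Si](CC)(CC)OC(C)(C)CCc1cc(/C=C/N2CCOCC2)ccc1OCc1ccccc1
A4 | alternative 2 | 3-[4-(tert-butyldimethylsilyloxy)-3-(3-methyl-3-triethylsilyloxybutyl)phenyl]-5-hydroxy-6-(3-methylbut-2-enyl)-7-(triisopropylsilyloxy)chromen-4-one | CC(C)=CCc1c(O[Si](C(C)C)(C(C)C)C(C)C)cc2occ(-c3ccc(O[Si](C)(C)C(C)(C)C)c(CCC(C)(C)O[Si](CC)(CC)CC)c3)c(=O)c2c1O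
A5 | alternative 2 | 5-[4-(tert-butyldimethylsilyloxy)-3-(3-methyl-3-triethylsilyloxybutyl)phenyl]-2-(diazoacetyl)pyran-4-one | [N-]=[N+]=CC(=O)c1cc(=O)c(-c2ccc(O[Si](C)(C)C(C)(C)C)c(CCC(C)(C)O[Si](CC)(CC)CC)c2)co1
A6 | alternative 2 | triisopropyl[(5-methylhex-4-en-1-ynyl)oxy]silane | CC(C)=CCC#CO[Si](C(C)C)(C(C)C)C(C)C
A7 | alternative 3 | 3-(3-bromo-4-hydroxyphenyl)-5,7-dihydroxychromen-4-one | O=c1c(-c2ccc(O)c(Br)c2)coc2cc(O)cc(O)c12
A8 | alternative 3 | phloroglucinol (benzene-1,3,5-triol) | Oc1cc(O)cc(O)c1
A9 | alternative 3 | 2-(3-bromo-4-hydroxyphenyl)-1-(2,4,6-trihydroxyphenyl)ethanone | O=C(Cc1ccc(O)c(Br)c1)c1c(O)cc(O)cc1O
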